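## Retrosynthetic overview
1. Cryptomerin A ⇒ its tetra-O-benzyl ether. Hydrogenolysis comes last, and the single OMe is carried in with p-anisaldehyde, so it never has to be told apart from the free OH groups.
2. The pyranone ring of the apigenin-type unit is formed last, by I2/DMSO oxidative cyclisation of a 2'-hydroxychalcone. The key C–C bond comes from an intermolecular Claisen–Schmidt aldol condensation of a 6-(4-formylphenoxy)flavone with 2-hydroxy-4,6-dibenzyloxyacetophenone.
3. Diaryl ether ⇒ SNAr of a 5,7-dibenzyloxy-6-hydroxyflavone on 4-fluorobenzaldehyde.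
4. The pyranone ring of the acacetin-type unit is formed first, by the same aldol/oxidative cyclisation pair. It starts from p-anisaldehyde and a 2,4-dibenzyloxy-3,6-dihydroxyacetophenone masked as its 3-O-MOM ether.
5. Both acetophenones ⇒ phloroacetophenone (dibenzylation, then Elbs para-hydroxylation, which fixes the 5,6,7-oxygenation pattern). All benzene rings are bought and only the two pyranone rings are built.

Assumption: the target SMILES holds no stereocentre and no hindered axis, so cryptomerin A is achiral and no enantioselective step is needed. The only stereo-elements on the way are E-chalcone double bonds and transient racemic centres, which are erased on aromatisation.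

## Route

Step 1
Reactants: 1 2,4,6-trihydroxyacetophenone
Product: 2 1-[2,4-bis(benzyloxy)-6-hydroxyphenyl]ethan-1-one
Conditions: BnBr (2.1 equiv), K2CO3 (2.2 equiv), DMF, 60 °C, 3 h
Reagents that add atoms: benzyl bromide, BrCc1ccccc1
Why: Williamson ether synthesis in which two phenols are alkylated and the last OH stays free because it is locked in a hydrogen bond to the acetyl C=O, leaving the 2'-OH needed for ring closure.

Step 2
Reactants: 2 1-[2,4-bis(benzyloxy)-6-hydroxyphenyl]ethan-1-one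
Product: 4 1-[2,4-bis(benzyloxy)-3,6-dihydroxyphenyl]ethan-1-one, via potassium aryl sulfate 3 (not isolated)
Conditions: K2S2O8 (1.2 equiv), aq KOH, pyridine, 15 °C to rt, 24 h; HCl to pH 4, filter off and recycle unreacted 2; then conc. HCl, 80 °C, 30 min, N2
Reagents that add atoms: potassium peroxodisulfate, [K+].[K+].[O-]S(=O)(=O)OOS(=O)(=O)[O-]
Why: Elbs persulfate oxidation, in which the phenoxide attacks peroxodisulfate through its only para carbon (between the two OBn groups) and acid hydrolysis of the aryl sulfate frees the new OH, so the regiochemistry is unambiguous.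

Step 3
Reactants: 4 1-[2,4-bis(benzyloxy)-3,6-dihydroxyphenyl]ethan-1-one
Product: 5 1-[2,4-bis(benzyloxy)-6-hydroxy-3-(methoxymethoxy)phenyl]ethan-1-one
Conditions: MOMCl (1.1 equiv), K2CO3 (1.5 equiv), acetone, 0 °C to rt, N2
Reagents that add atoms: chloromethyl methyl ether, COCCl
Why: Selective O-alkylation of the non-chelated 3-OH over the chelated 6-OH, which masks the hydroquinone so that neither KOH/air nor I2 can oxidise it to a quinone later.

Step 4
Reactants: 5 1-[2,4-bis(benzyloxy)-6-hydroxy-3-(methoxymethoxy)phenyl]ethan-1-one; 6 4-methoxybenzaldehyde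
Product: 8 (E)-1-[2,4-bis(benzyloxy)-6-hydroxy-3-(methoxymethoxy)phenyl]-3-(4-methoxyphenyl)prop-2-en-1-one, via racemic beta-hydroxy ketone 7 (not isolated)
Conditions: KOH (50% aq, 10 equiv), EtOH/THF, rt, 48 h, N2; then AcOH to pH 6
Reagents that add atoms: none
Why: Claisen–Schmidt crossed aldol condensation of a methyl ketone enolate with a non-enolisable aldehyde, where E1cB loss of water gives the more stable E-enone and the Bn and MOM ethers are inert to KOH.

Step 5
Reactants: 8 (E)-1-[2,4-bis(benzyloxy)-6-hydroxy-3-(methoxymethoxy)phenyl]-3-(4-methoxyphenyl)prop-2-en-1-one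
Product: 10 5,7-bis(benzyloxy)-6-(methoxymethoxy)-2-(4-methoxyphenyl)-4H-chromen-4-one, via racemic flavanone 9 (not isolated)
Conditions: I2 (10 mol%), DMSO, 120 °C, 2 h; aq Na2S2O3 wash
Reagents that add atoms: none
Why: I2/DMSO oxidative cyclisation, in which only the single free OH can close the ring by oxa-Michael addition and iodine-catalysed dehydrogenation with DMSO as terminal oxidant aromatises the pyranone; any partial MOM loss is harmless because step 6 removes the group anyway.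

Step 6
Reactants: 10 5,7-bis(benzyloxy)-6-(methoxymethoxy)-2-(4-methoxyphenyl)-4H-chromen-4-one
Product: 11 5,7-bis(benzyloxy)-6-hydroxy-2-(4-methoxyphenyl)-4H-chromen-4-one
Conditions: 2 M aq HCl, THF, 50 °C, 3 h
Reagents that add atoms: none
Why: Acid-catalysed acetal hydrolysis cleaves the MOM ether through its oxocarbenium ion under conditions too mild for benzyl or methyl aryl ethers.

Step 7
Reactants: 11 5,7-bis(benzyloxy)-6-hydroxy-2-(4-methoxyphenyl)-4H-chromen-4-one; 12 4-fluorobenzaldehyde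
Product: 13 4-{[5,7-bis(benzyloxy)-2-(4-methoxyphenyl)-4-oxo-4H-chromen-6-yl]oxy}benzaldehyde
Conditions: 12 (1.5 equiv), K2CO3 (2 equiv), DMF, 110 °C, 12 h
Reagents that add atoms: none
Why: SNAr (addition–elimination) of the only free phenoxide on a fluoride activated by the para-formyl group, run at the flavone stage where no enolisable methyl ketone can condense with the aldehyde.

Step 8 (key step)
Reactants: 13 4-{[5,7-bis(benzyloxy)-2-(4-methoxyphenyl)-4-oxo-4H-chromen-6-yl]oxy}benzaldehyde; 2 1-[2,4-bis(benzyloxy)-6-hydroxyphenyl]ethan-1-one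
Product: 15 5,7-bis(benzyloxy)-6-(4-{(E)-3-[2,4-bis(benzyloxy)-6-hydroxyphenyl]-3-oxoprop-1-en-1-yl}phenoxy)-2-(4-methoxyphenyl)-4H-chromen-4-one, via racemic beta-hydroxy ketone 14 (not isolated)
Conditions: 2 (1.2 equiv), KOH (50% aq, 10 equiv), EtOH/THF 1:1, rt, 36 h, N2; then 1 M HCl to pH 5
Reagents that add atoms: none
Why: Intermolecular Claisen–Schmidt aldol condensation that joins the two halves, with 13 as the only aldehyde and 2 as the only enolisable ketone, the flavone ring stable to KOH at rt, and E1cB dehydration giving the E-chalcone.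

Step 9
Reactants: 15 5,7-bis(benzyloxy)-6-(4-{(E)-3-[2,4-bis(benzyloxy)-6-hydroxyphenyl]-3-oxoprop-1-en-1-yl}phenoxy)-2-(4-methoxyphenyl)-4H-chromen-4-one
Product: 17 5,7-bis(benzyloxy)-6-{4-[5,7-bis(benzyloxy)-4-oxo-4H-chromen-2-yl]phenoxy}-2-(4-methoxyphenyl)-4H-chromen-4-one, via racemic flavanone 16 (not isolated)
Conditions: I2 (20 mol%), DMSO, 130 °C, 2 h; aq Na2S2O3 wash
Reagents that add atoms: none
Why: The same I2/DMSO oxidative cyclisation (oxa-Michael closure, then iodine-catalysed dehydrogenation) builds the second pyranone ring, and the finished flavone, diaryl ether and benzyl ethers are inert to it.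

Step 10
Reactants: 17 5,7-bis(benzyloxy)-6-{4-[5,7-bis(benzyloxy)-4-oxo-4H-chromen-2-yl]phenoxy}-2-(4-methoxyphenyl)-4H-chromen-4-one
Product: 18 cryptomerin A
Conditions: H2 (1 atm), 10% Pd/C, THF/MeOH 1:1, rt, 12 h
Reagents that add atoms: none
Why: Catalytic hydrogenolysis cleaves only the four benzylic C–O bonds, while the aryl methyl ether, the diaryl ether and the flavone C2=C3 bonds are untouched at 1 atm and rt.

## Compound list
1 | 2,4,6-trihydroxyacetophenone (phloroacetophenone) | CC(=O)c1c(O)cc(O)cc1O | starting material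
2 | 1-[2,4-bis(benzyloxy)-6-hydroxyphenyl]ethan-1-one | CC(=O)c1c(O)cc(OCc2ccccc2)cc1OCc3ccccc3 | intermediate
3 | potassium 3-acetyl-2,6-bis(benzyloxy)-4-hydroxyphenyl sulfate | CC(=O)c1c(O)cc(OCc2ccccc2)c(OS(=O)(=O)[O-])c1OCc3ccccc3.[K+] | intermediate
4 | 1-[2,4-bis(benzyloxy)-3,6-dihydroxyphenyl]ethan-1-one | CC(=O)c1c(O)cc(OCc2ccccc2)c(O)c1OCc3ccccc3 | intermediate
5 | 1-[2,4-bis(benzyloxy)-6-hydroxy-3-(methoxymethoxy)phenyl]ethan-1-one | CC(=O)c1c(O)cc(OCc2ccccc2)c(OCOC)c1OCc3ccccc3 | intermediate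
6 | 4-methoxybenzaldehyde (p-anisaldehyde) | COc1ccc(C=O)cc1 | starting material
7 | rac-1-[2,4-bis(benzyloxy)-6-hydroxy-3-(methoxymethoxy)phenyl]-3-hydroxy-3-(4-methoxyphenyl)propan-1-one | COc1ccc(C(O)CC(=O)c2c(O)cc(OCc3ccccc3)c(OCOC)c2OCc4ccccc4)cc1 | intermediate
8 | (E)-1-[2,4-bis(benzyloxy)-6-hydroxy-3-(methoxymethoxy)phenyl]-3-(4-methoxyphenyl)prop-2-en-1-one | COc1ccc(/C=C/C(=O)c2c(O)cc(OCc3ccccc3)c(OCOC)c2OCc4ccccc4)cc1 | intermediate
9 | rac-5,7-bis(benzyloxy)-6-(methoxymethoxy)-2-(4-methoxyphenyl)chroman-4-one | COc1ccc(C2CC(=O)c3c(OCc4ccccc4)c(OCOC)c(OCc5ccccc5)cc3O2)cc1 | intermediate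
10 | 5,7-bis(benzyloxy)-6-(methoxymethoxy)-2-(4-methoxyphenyl)-4H-chromen-4-one | COc1ccc(-c2cc(=O)c3c(OCc4ccccc4)c(OCOC)c(OCc5ccccc5)cc3o2)cc1 | intermediate
11 | 5,7-bis(benzyloxy)-6-hydroxy-2-(4-methoxyphenyl)-4H-chromen-4-one | COc1ccc(-c2cc(=O)c3c(OCc4ccccc4)c(O)c(OCc5ccccc5)cc3o2)cc1 | intermediate
12 | 4-fluorobenzaldehyde | O=Cc1ccc(F)cc1 | starting material
13 | 4-{[5,7-bis(benzyloxy)-2-(4-methoxyphenyl)-4-oxo-4H-chromen-6-yl]oxy}benzaldehyde | COc1ccc(-c2cc(=O)c3c(OCc4ccccc4)c(Oc5ccc(C=O)cc5)c(OCc6ccccc6)cc3o2)cc1 | intermediate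
14 | rac-5,7-bis(benzyloxy)-6-(4-{3-[2,4-bis(benzyloxy)-6-hydroxyphenyl]-1-hydroxy-3-oxopropyl}phenoxy)-2-(4-methoxyphenyl)-4H-chromen-4-one | COc1ccc(-c2cc(=O)c3c(OCc4ccccc4)c(Oc5ccc(C(O)CC(=O)c6c(O)cc(OCc7ccccc7)cc6OCc8ccccc8)cc5)c(OCc9ccccc9)cc3o2)cc1 | intermediate
15 | 5,7-bis(benzyloxy)-6-(4-{(E)-3-[2,4-bis(benzyloxy)-6-hydroxyphenyl]-3-oxoprop-1-en-1-yl}phenoxy)-2-(4-methoxyphenyl)-4H-chromen-4-one | COc1ccc(-c2cc(=O)c3c(OCc4ccccc4)c(Oc5ccc(/C=C/C(=O)c6c(O)cc(OCc7ccccc7)cc6OCc8ccccc8)cc5)c(OCc9ccccc9)cc3o2)cc1 | intermediate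
16 | rac-5,7-bis(benzyloxy)-6-{4-[5,7-bis(benzyloxy)-4-oxochroman-2-yl]phenoxy}-2-(4-methoxyphenyl)-4H-chromen-4-one | COc1ccc(-c2cc(=O)c3c(OCc4ccccc4)c(Oc5ccc(C6CC(=O)c7c(OCc8ccccc8)cc(OCc9ccccc9)cc7O6)cc5)c(OCc4ccccc4)cc3o2)cc1 | intermediate
17 | 5,7-bis(benzyloxy)-6-{4-[5,7-bis(benzyloxy)-4-oxo-4H-chromen-2-yl]phenoxy}-2-(4-methoxyphenyl)-4H-chromen-4-one (tetra-O-benzylcryptomerin A) | COc1ccc(-c2cc(=O)c3c(OCc4ccccc4)c(Oc5ccc(-c6cc(=O)c7c(OCc8ccccc8)cc(OCc9ccccc9)cc7o6)cc5)c(OCc4ccccc4)cc3o2)cc1 | intermediate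
18 | cryptomerin A, 6-[4-(5,7-dihydroxy-4-oxo-4H-chromen-2-yl)phenoxy]-5,7-dihydroxy-2-(4-methoxyphenyl)-4H-chromen-4-one (achiral) | COc1ccc(-c2cc(=O)c3c(O)c(Oc4ccc(-c5cc(=O)c6c(O)cc(O)cc6o5)cc4)c(O)cc3o2)cc1 | target

## Step count and risks
Total step count: 10. Longest linear sequence: 10 steps (1 to 18). Compound 2 from step 1 serves both halves and re-enters in step 8.

**Most likely to fail, first: step 2.** The Elbs oxidation attacks a para carbon flanked by two OBn groups. Conversion is usually modest (about 25–40 %, with 2 recovered), and 2 dissolves poorly in aqueous base. The fallback sets out from 2 and replaces persulfate chemistry by a phenol-to-quinone oxidation. [Bis(trifluoroacetoxy)iodo]benzene (2.2 equiv) in MeCN/H2O at 0 °C delivers water to the same para carbon and gives 2-acetyl-3,5-bis(benzyloxy)cyclohexa-2,5-diene-1,4-dione F1. This is reduced with Na2S2O4 in THF/H2O under N2, and the fallback comes back to the route at 4.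

**Second: step 7.** The phenoxide of 11 is flanked by two benzyloxy groups, so addition–elimination may be slow. The fallback sets out from 11 and swaps SNAr for a copper-catalysed Ullmann-type C–O cross-coupling made for hindered phenols. It uses 4-iodobenzaldehyde, CuI (10 mol%), picolinic acid (20 mol%) and K3PO4 in DMSO at 90 °C. It comes back to the route at 13 and makes no new compound on the way (entry F0).

**Third: step 8.** The large aldehyde 13 is poorly soluble, and its flavone ring could open slowly under hydroxide over a long reaction time. The fallback sets out from 13 and forms the same C–C bond by an intermolecular Claisen-type acylation at low temperature, without hydroxide.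
- Pinnick oxidation (NaClO2, NaH2PO4, 2-methylbut-2-ene, t-BuOH/THF/H2O) gives 4-{[5,7-bis(benzyloxy)-2-(4-methoxyphenyl)-4-oxo-4H-chromen-6-yl]oxy}benzoic acid F2.
- (COCl)2 with cat. DMF in CH2Cl2 gives 4-{[5,7-bis(benzyloxy)-2-(4-methoxyphenyl)-4-oxo-4H-chromen-6-yl]oxy}benzoyl chloride F3.
- The dilithium dianion of 2 (LiN(SiMe3)2, 3.2 equiv, THF, −78 °C) is C-acylated by the acid chloride. This gives 1-[2,4-bis(benzyloxy)-6-hydroxyphenyl]-3-(4-{[5,7-bis(benzyloxy)-2-(4-methoxyphenyl)-4-oxo-4H-chromen-6-yl]oxy}phenyl)propane-1,3-dione F4.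
- Cat. p-TsOH in toluene at 90 °C cyclodehydrates the diketone, and the fallback comes back to the route at 17, bypassing 15 and step 9.

## Further compounds
F1 | step 2 | 2-acetyl-3,5-bis(benzyloxy)cyclohexa-2,5-diene-1,4-dione | CC(=O)C1=C(OCc2ccccc2)C(=O)C(OCc3ccccc3)=CC1=O
F0 | step 7 | none | none
F2 | step 8 | 4-{[5,7-bis(benzyloxy)-2-(4-methoxyphenyl)-4-oxo-4H-chromen-6-yl]oxy}benzoic acid | COc1ccc(-c2cc(=O)c3c(OCc4ccccc4)c(Oc5ccc(C(=O)O)cc5)c(OCc6ccccc6)cc3o2)cc1
F3 | step 8 | 4-{[5,7-bis(benzyloxy)-2-(4-methoxyphenyl)-4-oxo-4H-chromen-6-yl]oxy}benzoyl chloride | COc1ccc(-c2cc(=O)c3c(OCc4ccccc4)c(Oc5ccc(C(=O)Cl)cc5)c(OCc6ccccc6)cc3o2)cc1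
F4 | step 8 | 1-[2,4-bis(benzyloxy)-6-hydroxyphenyl]-3-(4-{[5,7-bis(benzyloxy)-2-(4-methoxyphenyl)-4-oxo-4H-chromen-6-yl]oxy}phenyl)propane-1,3-dione | COc1ccc(-c2cc(=O)c3c(OCc4ccccc4)c(Oc5ccc(C(=O)CC(=O)c6c(O)cc(OCc7ccccc7)cc6OCc8ccccc8)cc5)c(OCc9ccccc9)cc3o2)cc1
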